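starting material 0.50 mM; second substrate 0.500 equiv; reagent 1.00 equiv; free catalyst 0.28 mol%; time 6.0 min

    starting material + free catalyst ⇌ catalyst intermediate A (K1 = 4700 /M, k1 = 1.9 × 10⁵ /M/s)
    reagent + catalyst intermediate A → free catalyst + target (k2 = 3.3 × 10⁵ /M/s)
    second substrate + free catalyst ⇌ catalyst intermediate B (K3 = 3800 /M, k3 = 2.2 × 10⁶ /M/s)
    reagent + catalyst intermediate B → free catalyst + second product (k4 = 1.8 × 10⁵ /M/s)
    starting material + reagent → uncatalysed product (k5 = 97 /M/s)

- how much target there is at 6.0 min, in percent of the starting material charged
- how much uncatalysed product there is at 6.0 min, in percent of the starting material charged

**Reagent count.** Each reagent molecule that reacts leaves in one product molecule and the catalyst comes back, so target, second product and uncatalysed product add up to the reagent consumed. The flask holds 0.500 mM of reagent against 0.750 mM of the two substrates together, which makes reagent the limiting reagent. The half-lives of starting material by the uncatalysed step alone and by the forward step into the catalyst alone, the other charges held, are 0.24 min and 2.6 s, far shorter than 6.0 min, so we treat the reading as an end point and ask how the reagent is shared.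

**Bench rule.** At the bench we count a catalysed route at the speed with which substrate enters the catalyst, trusting that what enters goes on to product. We call catalyst lead the forward rate of starting material into the catalyst, with the charged catalyst counted as free, over the rate of its uncatalysed reaction, both at the charges: 5.48. We expect target over uncatalysed product, the selectivity factor, to lie near this figure, and probably below it, since each binding equilibrium constant times its charged substrate, 2.4 for starting material and 0.95 for second substrate, is not small, and binding takes catalyst out of the free form.

**Its border.** With c_reagent as charged, catalyst intermediate A goes on at 165 /s and falls back at 40.4 /s, a ratio of 4.08, so the trust in going on holds for it at the start. The two rates become equal once c_reagent has fallen to 24.5 % of its charge. For catalyst intermediate B the same ratio is 0.155, so that trust fails there from the start, and our reckoning stops at the factor, with second product unreckoned.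

**The run.** The forecast says 56 % target and 14 % uncatalysed product, holding that “the yields depend only on how the reagent is split”. The flask gives 54.4 % and 14.7 % at 6.0 min, a ratio of amounts over the whole run of 3.69, lower than the lead of 5.48, which is a ratio of starting rates. Reagent left then is 0 %, and second product reads 0.155 mM. In this flask the ratio read is 0.674 of the lead. The neighbour flask with 0.07 mol% of catalyst has a lead of 1.37, and that same fraction of it makes 0.923. That neighbour flask reads 36.1 % target and 38.7 % uncatalysed product, a ratio of 0.933.

The numbers of this flask are made up; no experiment stands behind them.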